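The side-chain carbonyl, its CH2 and ring carbon C5 form an aldol array, C(=O)–CH2–C(OH), centred on the only stereocentre, a fully substituted carbon of the cyclohexenone ring. The route cuts this array between carbonyl carbon and CH2 and masks it as a spiro-isoxazoline. In the key step the nitrile oxide of the C18 linoleyl chain adds across the exocyclic C5=CH2 bond of an enantiopure, silyl-protected 5-methylidenecyclohex-2-enol. One operation joins both fragments, makes the C–C and the tertiary C–O bond, and sets C5 by relay from the allylic C1 stereocentre, which later vanishes as the enone carbonyl. N–O cleavage, desilylation and allylic oxidation finish the synthesis.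

Key step: step 6

Remark: ring positions are numbered as in the target (C1 carbonyl carbon, C2=C3, C4, C5 carbinol carbon, C6) in all ring compounds; linoleyl bromide 11 is assumed to be purchasable as a lipid building block.

Step 1
Reactants: 1 3-chloro-2-(chloromethyl)prop-1-ene; 2 vinylmagnesium bromide
Product: 3 2-(chloromethyl)penta-1,4-diene
Conditions: 1 (3 equiv), CuBr·SMe2 (5 mol%), THF, −30 to 0 °C; distillation
Reagents that add atoms: none
Why: Copper-catalysed allylic substitution of an allylic chloride by a vinyl Grignard reagent; direct and allylically transposed attack on the symmetric dichloride give the same skipped diene, and the excess of 1 should hold back a second substitution.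

Step 2
Reactants: 3 2-(chloromethyl)penta-1,4-diene; 4 acrolein
Product: 8 (3S)-5-methylideneocta-1,7-dien-3-ol, via allylic Grignard reagent 5 (not isolated), via allylborane 6 (not isolated), via borinate ester 7 (not isolated)
Conditions: Mg, THF, 0 °C; (−)-Ipc2BOMe, Et2O, −78 °C to rt; 4, −78 °C; NaOH, H2O2, 0 °C to rt
Reagents that add atoms: none
Why: Brown asymmetric allylboration with a 2-substituted (methallyl-type) allylborane; the chair Zimmerman–Traxler transition state under control of the isopinocampheyl groups from (+)-α-pinene should deliver the allyl unit to one face of acrolein and set C3 as (S), the sense known for allyl and methallyl transfer.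

Step 3
Reactants: 8 (3S)-5-methylideneocta-1,7-dien-3-ol
Product: 9 tert-butyl{[(3S)-5-methylideneocta-1,7-dien-3-yl]oxy}diphenylsilane
Conditions: TBDPSCl, imidazole, DMF, rt
Reagents that add atoms: tert-butyl(chloro)diphenylsilane (TBDPSCl), CC(C)(C)[Si](Cl)(c1ccccc1)c1ccccc1
Why: Standard silylation of a secondary allylic alcohol; the bulky group is chosen as the facial control element of step 6 and makes the material non-volatile.

Step 4
Reactants: 9 tert-butyl{[(3S)-5-methylideneocta-1,7-dien-3-yl]oxy}diphenylsilane
Product: 10 tert-butyl{[(1S)-5-methylidenecyclohex-2-en-1-yl]oxy}diphenylsilane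
Conditions: second-generation Grubbs catalyst RuCl2(=CHPh)(PCy3)(SIMes) (2 mol%), 1,4-benzoquinone (10 mol%), CH2Cl2 (0.01 M), 40 °C
Reagents that add atoms: none
Why: Ring-closing metathesis of the two monosubstituted vinyl groups closes the six-membered ring, the 1,1-disubstituted methylidene stays a bystander because it could only close three- or four-membered rings, benzoquinone should suppress hydride-mediated alkene migration, and the stereocentre is untouched.

Step 5
Reactants: 11 (6Z,9Z)-18-bromooctadeca-6,9-diene (linoleyl bromide)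
Product: 12 (6Z,9Z)-18-nitrooctadeca-6,9-diene
Conditions: AgNO2, Et2O, 0 °C to rt, dark
Reagents that add atoms: silver nitrite, [Ag+].[O-]N=O
Why: Victor Meyer reaction; silver-assisted displacement of a primary bromide by nitrite favours N-alkylation, and the Z,Z-skipped diene is inert.

Step 6
Reactants: 10 tert-butyl{[(1S)-5-methylidenecyclohex-2-en-1-yl]oxy}diphenylsilane; 12 (6Z,9Z)-18-nitrooctadeca-6,9-diene
Product: 14 (5S,7S)-7-{[tert-butyl(diphenyl)silyl]oxy}-3-[(8Z,11Z)-heptadeca-8,11-dien-1-yl]-1-oxa-2-azaspiro[4.5]deca-2,8-diene, via nitrile oxide 13 (not isolated)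
Conditions: PhNCO (3 equiv), Et3N (0.2 equiv), toluene, 50 °C, 12 (1.5 equiv) added by syringe pump over 10 h
Reagents that add atoms: none
Why: Phenyl isocyanate dehydrates the nitronate of 12 to nitrile oxide 13 (Mukaiyama nitrile oxide generation), which adds to the C5=CH2 bond of 10 in a concerted Huisgen [3+2] nitrile oxide–alkene cycloaddition, the isoxazoline route to aldols. The five-membered isoxazoline ring closes in the cycloaddition itself, both bonds forming suprafacially on one alkene face, and the normal regiochemistry of 1,1-disubstituted alkenes puts the dipole carbon on the CH2 terminus and the oxygen on the fully substituted ring carbon. The new spiro centre is controlled by the C1 silyloxy group: in the half-chair with pseudoaxial OTBDPS the syn face of the methylidene is shielded by a 1,3-diaxial-type contact, and in the half-chair with pseudoequatorial OTBDPS the torsionally favoured axial approach, eased by the missing axial hydrogen at sp2 C3, is again the anti face, so oxygen should enter trans to OTBDPS and give (5S). Chemoselectivity is needed against the ring C2=C3 bond and the two Z-alkenes of the chain; all three are 1,2-disubstituted and react far more slowly with nitrile oxides than a 1,1-disubstituted methylidene, and C2=C3 is further screened by the silyl ether. Slow addition of 12 keeps 13 dilute and should hold back its dimerisation. Any minor C5 epimer is a diastereomer at this stage and should be removable by chromatography.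

Step 7
Reactants: 14 (5S,7S)-spiro-isoxazoline silyl ether
Product: 16 (10Z,13Z)-1-[(1R,5S)-5-{[tert-butyl(diphenyl)silyl]oxy}-1-hydroxycyclohex-3-en-1-yl]nonadeca-10,13-dien-2-one, via hydroxy imine 15 (not isolated)
Conditions: Mo(CO)6 (1.1 equiv), MeCN/H2O (10:1), 80 °C
Reagents that add atoms: water, O
Why: Reductive N–O cleavage of a 2-isoxazoline with Mo(CO)6 in wet acetonitrile gives the β-hydroxy imine, which water hydrolyses to the ketone; alkenes and silyl ether are not reduced and the C5–O bond is not broken, so the configuration is retained (the descriptor changes only through CIP priorities).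

Step 8
Reactants: 16 β-hydroxy ketone silyl ether
Product: 17 (10Z,13Z)-1-[(1R,5S)-1,5-dihydroxycyclohex-3-en-1-yl]nonadeca-10,13-dien-2-one
Conditions: TBAF, AcOH (1:1), THF, 0 °C to rt
Reagents that add atoms: none
Why: Fluoride-mediated desilylation; buffering with acetic acid should keep the medium from triggering retro-aldol cleavage or dehydration of the β-hydroxy ketone.

Step 9
Reactants: 17 diol ketone
Product: 18 (5S)-5-hydroxy-5-[(10Z,13Z)-2-oxononadeca-10,13-dien-1-yl]cyclohex-2-en-1-one
Conditions: activated MnO2 (excess), CH2Cl2, rt; filtration through Celite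
Reagents that add atoms: none
Why: Chemoselective MnO2 oxidation of the allylic secondary alcohol under neutral heterogeneous conditions; the tertiary alcohol cannot be oxidised, the temporary C1 stereocentre is erased, and the acid- and base-sensitive β-hydroxy enone appears only in the last and mildest step.

Compound list
1 | 3-chloro-2-(chloromethyl)prop-1-ene | C=C(CCl)CCl | starting material
2 | vinylmagnesium bromide | C=C[Mg]Br | starting material
3 | 2-(chloromethyl)penta-1,4-diene | C=CCC(=C)CCl | intermediate
4 | acrolein (prop-2-enal) | C=CC=O | starting material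
5 | (2-methylidenepent-4-en-1-yl)magnesium chloride | C=CCC(=C)C[Mg]Cl | intermediate
6 | B-(2-methylidenepent-4-en-1-yl)diisopinocampheylborane, isopinocampheyl groups from (+)-α-pinene | C=CCC(=C)CB([C@@H]1C[C@@H]2C[C@H]([C@H]1C)C2(C)C)[C@@H]1C[C@@H]2C[C@H]([C@H]1C)C2(C)C | intermediate
7 | diisopinocampheylborinate ester of 8 | C=C[C@@H](OB([C@@H]1C[C@@H]2C[C@H]([C@H]1C)C2(C)C)[C@@H]1C[C@@H]2C[C@H]([C@H]1C)C2(C)C)CC(=C)CC=C | intermediate
8 | (3S)-5-methylideneocta-1,7-dien-3-ol | C=C[C@@H](O)CC(=C)CC=C | intermediate
9 | tert-butyl{[(3S)-5-methylideneocta-1,7-dien-3-yl]oxy}diphenylsilane | C=C[C@@H](O[Si](c1ccccc1)(c1ccccc1)C(C)(C)C)CC(=C)CC=C | intermediate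
10 | tert-butyl{[(1S)-5-methylidenecyclohex-2-en-1-yl]oxy}diphenylsilane | CC(C)(C)[Si](O[C@@H]1C=CCC(=C)C1)(c1ccccc1)c1ccccc1 | intermediate
11 | (6Z,9Z)-18-bromooctadeca-6,9-diene (linoleyl bromide) | CCCCC/C=C\C/C=C\CCCCCCCCBr | starting material
12 | (6Z,9Z)-18-nitrooctadeca-6,9-diene | CCCCC/C=C\C/C=C\CCCCCCCC[N+](=O)[O-] | intermediate
13 | (9Z,12Z)-octadeca-9,12-dienenitrile oxide | CCCCC/C=C\C/C=C\CCCCCCCC#[N+][O-] | intermediate
14 | (5S,7S)-7-{[tert-butyl(diphenyl)silyl]oxy}-3-[(8Z,11Z)-heptadeca-8,11-dien-1-yl]-1-oxa-2-azaspiro[4.5]deca-2,8-diene (ring O trans to OTBDPS) | CC(C)(C)[Si](O[C@@H]1C=CC[C@]2(CC(CCCCCCC/C=C\C/C=C\CCCCC)=NO2)C1)(c1ccccc1)c1ccccc1 | intermediate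
15 | β-hydroxy imine, C=NH in place of the side-chain C=O of 16 | CC(C)(C)[Si](O[C@@H]1C=CC[C@](O)(CC(=N)CCCCCCC/C=C\C/C=C\CCCCC)C1)(c1ccccc1)c1ccccc1 | intermediate
16 | (10Z,13Z)-1-[(1R,5S)-5-{[tert-butyl(diphenyl)silyl]oxy}-1-hydroxycyclohex-3-en-1-yl]nonadeca-10,13-dien-2-one | CC(C)(C)[Si](O[C@@H]1C=CC[C@](O)(CC(=O)CCCCCCC/C=C\C/C=C\CCCCC)C1)(c1ccccc1)c1ccccc1 | intermediate
17 | (10Z,13Z)-1-[(1R,5S)-1,5-dihydroxycyclohex-3-en-1-yl]nonadeca-10,13-dien-2-one (the two OH groups trans) | O[C@@H]1C=CC[C@](O)(CC(=O)CCCCCCC/C=C\C/C=C\CCCCC)C1 | intermediate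
18 | (5S)-5-hydroxy-5-[(10Z,13Z)-2-oxononadeca-10,13-dien-1-yl]cyclohex-2-en-1-one | CCCCC/C=C\C/C=C\CCCCCCCC(=O)C[C@@]1(O)CC=CC(=O)C1 | target

Total step count: 9. Longest linear sequence: 8 steps (1, 2, 3, 4, 6, 7, 8, 9).

Steps most likely to fail

Step 6. Facial selectivity at the methylidene may be only modest. Dimerisation of the aliphatic nitrile oxide, or its addition to the chain alkenes, may also outrun the wanted cycloaddition. The fallback sets out from 10 and comes back at 16.
- mCPBA/NaHCO3 in CH2Cl2 at 0 °C should epoxidise the unhindered methylidene anti to the silyl ether and give the spiro-epoxide F1. Its minor epimer can be removed before any lipid is committed.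
- PhSO2Na in DMF at 90 °C opens the epoxide at its CH2 to the hydroxy sulfone F2.
- The dianion of F2 (n-BuLi, THF, −78 °C) is acylated with half an equivalent of commercial methyl linoleate. This Claisen-type acylation makes the same C–C bond without touching C5 and gives the keto sulfone F3. The second equivalent of dianion serves as base and is recovered.
- SmI2 in THF/MeOH at −78 °C removes the sulfonyl group and gives 16, so step 7 is bypassed as well.

Step 7. Retro-aldol fragmentation of the tertiary aldol, or migration of the skipped diene, may occur under molybdenum carbonyl at 80 °C. The fallback sets out from 14 and comes back at 16.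
- LiAlH4 in Et2O at 0 °C reduces C=N and N–O at low temperature to the amino alcohol F4, as a mixture of amine epimers.
- Quinone-mediated transamination with 3,5-di-tert-butyl-1,2-benzoquinone in MeOH/THF follows, then hydrolysis with aqueous oxalic acid. This converts the CH–NH2 group into the ketone of 16.

Step 2. Wurtz coupling during formation of the allylic Grignard reagent, and erosion of enantioselectivity by magnesium salts, may spoil the allylboration. The fallback sets out from 3 and 4 and comes back at 8.
- A zinc Barbier reaction in THF/aqueous NH4Cl gives the racemic alcohol F5.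
- Sharpless kinetic resolution follows (Ti(OiPr)4, D-(−)-DIPT, TBHP 0.6 equiv, 4 Å molecular sieves, CH2Cl2, −20 °C). It should consume the (R)-enantiomer as the epoxy alcohol F6 and leave 8 unreacted. The non-allylic alkenes are not epoxidised by this system.

Further compounds
F1 | step 6 | (3R,5S)-5-{[tert-butyl(diphenyl)silyl]oxy}-1-oxaspiro[2.5]oct-6-ene | CC(C)(C)[Si](O[C@@H]1C=CC[C@]2(CO2)C1)(c1ccccc1)c1ccccc1
F2 | step 6 | (1R,5S)-5-{[tert-butyl(diphenyl)silyl]oxy}-1-[(phenylsulfonyl)methyl]cyclohex-3-en-1-ol | CC(C)(C)[Si](O[C@@H]1C=CC[C@](O)(CS(=O)(=O)c2ccccc2)C1)(c1ccccc1)c1ccccc1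
F3 | step 6 | (10Z,13Z)-1-[(1R,5S)-5-{[tert-butyl(diphenyl)silyl]oxy}-1-hydroxycyclohex-3-en-1-yl]-1-(phenylsulfonyl)nonadeca-10,13-dien-2-one, both epimers at the sulfonyl carbon | CC(C)(C)[Si](O[C@@H]1C=CC[C@](O)(C(C(=O)CCCCCCC/C=C\C/C=C\CCCCC)S(=O)(=O)c2ccccc2)C1)(c1ccccc1)c1ccccc1
F4 | step 7 | (1S,5S)-1-[(10Z,13Z)-2-aminononadeca-10,13-dien-1-yl]-5-{[tert-butyl(diphenyl)silyl]oxy}cyclohex-3-en-1-ol, both amine epimers | CC(C)(C)[Si](O[C@@H]1C=CC[C@](O)(CC(N)CCCCCCC/C=C\C/C=C\CCCCC)C1)(c1ccccc1)c1ccccc1
F5 | step 2 | racemic 5-methylideneocta-1,7-dien-3-ol | C=CC(O)CC(=C)CC=C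
F6 | step 2 | (1R)-3-methylidene-1-[(2S)-oxiran-2-yl]hex-5-en-1-ol | C=CCC(=C)C[C@@H](O)[C@@H]1CO1
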